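## The problem

Compound 16 is a trans-2,3-disubstituted 2,3-dihydrobenzofuran. Ring B (O1, C2, C3, C3a, C7a) is fused to the benzo ring A; C2 carries the 3,4,5-trimethoxyphenyl ring C, C3 a hydroxymethyl group, and C5 of ring A, para to O1, an (E)-3-hydroxyprop-1-enyl chain. Rings A and C are ordinary benzenoid building blocks, so the task is to join ring C to C2 and a one-carbon unit to C3 while fixing C2 as R and C3 as S. The two stereocentres are adjacent and trans, the more stable arrangement, so each could in principle steer the other. C2, however, is a benzylic ether carbon with no acidifying neighbour and cannot be corrected later by simple epimerisation, so the absolute configuration has to be introduced in the bond-forming event itself. The fragile points are: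

- the benzylic C2–O1 bond, ionisable by strong acid because ring C is electron-rich;
- any intermediate with a carbonyl group on C3, where enolisation can expel O1 or lead towards an aromatic benzofuran and erase stereochemistry;
- ring C towards strong oxidants;
- the cinnamyl alcohol, which is best made last.

The C5 side chain has to travel as a masked formyl group, because neither a free aldehyde nor a halide survives organolithium chemistry. The enabling feature is that O1–C2–C3 of ring B is the enol-ether unit of a benzofuran: ring B of 16 is a benzofuran whose C2=C3 bond has taken up an aryl group at C2 and a carbon substituent at C3 from opposite faces. The C2–H bond of a benzofuran is readily lithiated, and a boron-ate complex at C2 makes C3 nucleophilic while holding the aryl group ready to migrate to C2.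

## Retrosynthesis

The (E)-allylic alcohol of 16 is disconnected first. Its oxidation level goes back to the methyl enoate 15, and the side-chain C=C bond of 15 is cut to aldehyde 14 and a two-carbon stabilised ylide. A cross-coupling of a C5 halide with a three-carbon alkene would be shorter on paper, but a C5 halide cannot pass through the C2 lithiation on which the plan rests, whereas a formyl group can be masked. The forward steps ask only for an E-selective Wittig olefination and a 1,2-reduction beside an unprotected primary alcohol.

Aldehyde 14 is unmasked from dioxolane 13. The hydroxymethyl carbon of 13 is taken as the first carbon of an allyl group: 13 comes from reduction of aldehyde 12, 12 from cleavage of the C=C bond of the propenyl compound 11, and 11 from the allyl compound 10 by a one-position double-bond shift. This two-step detour is accepted because an allyl cation on palladium is the carbon electrophile for which an enantioselective C3 attack with migration to C2 has a close model; a one-carbon electrophile has no such asymmetric version. The forward steps must stop the alkene after one shift, since further travel would reach C3, and must reduce 12 before it can enolise.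

The C2–H bond of 10 is traced to a C2–B bond in the pinacol boronate 9. Boron is there only because it delivered ring C to C2. It must leave by protodeboronation with retention, so that ring C stays trans to the allyl group. Compound 9 is no simpler than 10, but it is the direct product of a three-component coupling.

In 9 the C2–aryl and C3–allyl bonds are cut together. This returns benzofuran 2 (as its C2-lithio derivative 7), the aryl pinacol boronate 5 and allyl acetate 6. Compounds 7 and 5 combine to the boron-ate complex 8, and allylation of 8 at C3 drives ring C from boron to C2. Against stepwise routes (C2 arylation followed by an asymmetric reduction or addition at the aromatic C2=C3 bond), this cut makes both skeletal bonds and both stereocentres in one operation from three flat, achiral components. It also makes the trans relation a consequence of mechanism. It asks that an oxygen-heterocycle boronate be nucleophilic enough at C3 for a cationic allylpalladium complex, and that a chiral diphosphine on palladium distinguish the faces of C3.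

Benzofuran 2 is the dioxolane of the commercial aldehyde 1, and boronate 5 is the ester of the commercial boronic acid 3 with pinacol 4. Neither step creates a stereocentre.

## Roads not taken

Alternative 1: The cut is the O1–C2 bond of ring B and, one stage earlier, the C2–C3 bond together with the O–CH2 bond of an oxetane.

- Forward key step: Paternò–Büchi irradiation of 3,4,5-trimethoxybenzaldehyde A1 with methyl 4-(tert-butyldimethylsilyloxy)-3-vinylbenzoate A2 would give the trans-2,3-diaryloxetane A3. After desilylation the phenoxide would open the oxetane at its benzylic carbon with inversion, closing ring B and freeing the hydroxymethyl group of 16 at the right oxidation level.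
- Merits: two bonds and the relative configuration arise in one step from trivial materials, ring strain drives the closure of ring B, and no carbon has to be excised at C3.
- Weak points:
  - A3 can only be racemic, so a single enantiomer of 16 would need a resolution that discards half the material.
  - The excited aryl aldehyde is a triplet sensitiser for a styrene such as A2, which diverts the reaction to dimerisation and polymerisation of A2.
  - The electron-rich A1 has a low-lying π,π* triplet that is poor in oxetane formation.
  - Biradical closure gives cis/trans mixtures.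
  - The C5 ester still has to be taken to the allylic alcohol, so the end-game is no shorter.
- Comparison: this road is shorter and cheaper to the racemic core and avoids the two-carbon excision. The chosen plan sets the absolute configuration by a catalyst in the bond-forming step, which a photochemical cycloaddition of this kind cannot do.

Alternative 2: The cut is O1–C2 together with the bond from C3 to its carbonyl carbon.

- Forward key step: the hydroxystilbene A4, under divalent palladium (Pd(OCOCF3)2 with a chiral bis(oxazoline) ligand) in an oxidative methoxycarbonylating cyclisation, would add the phenol oxygen to the alkene carbon bearing ring C and trap the C3–palladium bond as a methyl ester, giving A5. One hydride reduction of both ester groups would then give 16.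
- Merits: it is by far the shortest road, about four steps. Both side-chain carbons arrive at the ester level and are finished by the same reduction. Epimerisation at C3 next to the ester could only help, since trans is favoured.
- Weak points:
  - The closure is 5-endo onto a 1,2-disubstituted stilbene, whereas enantioselective oxypalladations with precedent are exo closures onto alkenes that block or steer β-hydride elimination.
  - The C3–palladium intermediate has C2–H beside it, and β-hydride elimination, which aromatises ring B and is the usual fate of 2-hydroxystilbenes under divalent palladium, competes with carbonyl insertion.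
  - The acrylate alkene of A4 is a second binding site for the metal.
  - The C3 ester of A5 has O1 in the β-position, so retro-oxa-Michael opening could racemise C2.
- Comparison: in step count this road is clearly better, about half the length, and it needs no carbon excision. The chosen plan sets three things against it. Its key step differs from its closest model only in the heteroatom, with the same catalyst, electrophile and mode of induction, whereas here the closure mode must change and a dominant side pathway must be suppressed. The trans relation comes from a stereospecific migration. No C3 carbonyl compound is ever isolated.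

Alternative 3: The cut runs through ring A, at C3a–C4 and C7a–C7.

- Forward key step: the enantiopure trans lactone A6, O-silylated at its enolate oxygen in the flask, would undergo an inverse-electron-demand Diels–Alder reaction with methyl coumalate A7. Decarboxylation and loss of the silyloxy group would aromatise the adduct to the ester A8, with the ester at C5.
- Merits: both stereocentres are made beforehand on a five-membered lactone by well-understood chemistry and are untouched by the key step. The regiochemistry of ring A follows from the polarisation of A7. No transition metal is needed.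
- Weak points:
  - A6 needs its own asymmetric synthesis of several steps.
  - Ring A, which can be bought as part of 1, is built from scratch.
  - The reacting ketene-acetal carbon is next to the substituted C3, so the cycloaddition is hindered and needs heat.
  - In the aromatisation the carbon that becomes C7a carries two oxygens and may expel O1 instead of the silyloxy group, which would open ring B.
  - A8 still needs four or five steps to 16.
- Comparison: stereochemically this is the safest of the four and better than the chosen plan in that respect, since nothing rests on an untested asymmetric induction. The chosen plan sets against it a markedly shorter sequence and the use of rings A and C as bought.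

Key step: step 3

Assumption: which BINAP enantiomer leads to (2R,3R)-9 cannot be derived with certainty for the oxygen heterocycle; the sense of induction is to be established on the first run.

## Steps

Step 1
Reactants: 1 benzofuran-5-carbaldehyde
Product: 2 5-(1,3-dioxolan-2-yl)benzofuran
Conditions: HOCH2CH2OH, pyridinium p-toluenesulfonate (cat.), toluene, reflux, Dean–Stark
Reagents that add atoms: ethylene glycol, OCCO
Why: Acid-catalysed acetalisation driven by azeotropic removal of water; the mild pyridinium acid spares the acid-sensitive benzofuran, and the dioxolane withstands n-BuLi and keeps ring A from being electron-poor in step 3.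

Step 2
Reactants: 3 (3,4,5-trimethoxyphenyl)boronic acid; 4 pinacol
Product: 5 4,4,5,5-tetramethyl-2-(3,4,5-trimethoxyphenyl)-1,3,2-dioxaborolane
Conditions: MgSO4, Et2O, rt
Reagents that add atoms: none
Why: Boronic ester formation by condensation of a boronic acid with a 1,2-diol, completed by the drying agent; it should give an anhydrous, boroxine-free ester that does not quench the organolithium of step 3.

Step 3
Reactants: 2 5-(1,3-dioxolan-2-yl)benzofuran; 5 4,4,5,5-tetramethyl-2-(3,4,5-trimethoxyphenyl)-1,3,2-dioxaborolane; 6 allyl acetate
Product: 9 2-[(2R,3R)-3-allyl-5-(1,3-dioxolan-2-yl)-2-(3,4,5-trimethoxyphenyl)-2,3-dihydrobenzofuran-2-yl]-4,4,5,5-tetramethyl-1,3,2-dioxaborolane, via 2-lithiobenzofuran acetal 7 (not isolated), via lithium boronate complex 8 (not isolated)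
Conditions: n-BuLi (1.0 equiv), THF, −78 °C; 5, −78 °C to rt; then Pd2(dba)3 (2.5 mol%), BINAP (6 mol%, the one enantiomer that leads to (2R,3R)-9), 6, THF, rt
Reagents that add atoms: n-butyllithium, [Li]CCCC (supplies lithium to 7 and 8; none of its atoms remain in 9)
Why: Proposed new method: n-BuLi removes the most acidic proton of 2 (C2–H) to give 7, which adds to the boron of 5 to give the tetracoordinate boronate 8. Zerovalent palladium with BINAP ionises allyl acetate to a cationic π-allyl complex that is attacked, outer sphere, by C3 of 8 (the enol-ether carbon β to boron); as the C3–allyl bond forms, the trimethoxyphenyl group shifts from boron to C2 on the face opposite the incoming allyl group, giving the neutral boronic ester 9 and lithium acetate. The closest known reaction type is the enantioselective three-component coupling of 2-indolyl boronate complexes with allylic acetates under the same Pd2(dba)3/BINAP catalyst; the oxygen analogue is untested, but furan-2-yl boronate complexes are known to take carbon electrophiles with a 1,2-shift, and the positive charge developing at C2 is stabilised by O1 as it is by nitrogen in the indole case. No ring is closed: ring B is supplied by the benzofuran and is dearomatised. C3 is set by the chiral diphosphine on palladium, which selects the face of C3 that meets the π-allyl cation, and C2 is set by the stereospecific anti relation between electrophile and migrating group, so ring C and the allyl group end trans and enantio- and diastereocontrol are coupled. The step needs attack at C3 in preference to transfer of a carbon ligand from boron to palladium: the chelating diphosphine leaves no free site on the allylpalladium cation, the aryl group is the only carbon ligand on boron free to migrate, and one equivalent of n-BuLi leaves no butyl boronate that could compete. The C5 dioxolane, unlike a free formyl group, does not withdraw electron density from O1 and so keeps C3 as nucleophilic as the parent benzofuran allows.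

Step 4
Reactants: 9 2-[(2R,3R)-3-allyl-5-(1,3-dioxolan-2-yl)-2-(3,4,5-trimethoxyphenyl)-2,3-dihydrobenzofuran-2-yl]-4,4,5,5-tetramethyl-1,3,2-dioxaborolane
Product: 10 (2R,3R)-3-allyl-5-(1,3-dioxolan-2-yl)-2-(3,4,5-trimethoxyphenyl)-2,3-dihydrobenzofuran
Conditions: Bu4NF·3H2O (3 equiv), toluene, rt to 45 °C
Reagents that add atoms: none
Why: Fluoride-promoted protodeboronation of a tertiary benzylic pinacol boronate: fluoride adds to boron and the C–B bond of the fluoroboronate is protonated by water on the boron-bearing face (retention) in a non-polar solvent, so the new C2–H is cis to the allyl group and ring C stays trans to it; the same operation is known for tertiary benzylic and indolin-2-yl boronic esters.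

Step 5
Reactants: 10 (2R,3R)-3-allyl-5-(1,3-dioxolan-2-yl)-2-(3,4,5-trimethoxyphenyl)-2,3-dihydrobenzofuran
Product: 11 (2R,3R)-5-(1,3-dioxolan-2-yl)-3-[(E)-prop-1-enyl]-2-(3,4,5-trimethoxyphenyl)-2,3-dihydrobenzofuran
Conditions: Pd(dba)2 (2 mol%), P(t-Bu)3 (2 mol%), i-PrCOCl (2 mol%), toluene, 80 °C
Reagents that add atoms: none
Why: Alkene isomerisation by a bulky palladium hydride formed in the flask (hydropalladation, then β-hydride elimination); this hydride adds to monosubstituted alkenes only, so the double bond should move one position and stop before the hindered C3, and any Z isomer is harmless because the alkene is cleaved next.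

Step 6
Reactants: 11 (2R,3R)-5-(1,3-dioxolan-2-yl)-3-[(E)-prop-1-enyl]-2-(3,4,5-trimethoxyphenyl)-2,3-dihydrobenzofuran
Product: 13 [(2R,3S)-5-(1,3-dioxolan-2-yl)-2-(3,4,5-trimethoxyphenyl)-2,3-dihydrobenzofuran-3-yl]methanol, via dihydrobenzofuran-3-carbaldehyde 12 (not isolated)
Conditions: O3, CH2Cl2/MeOH, −78 °C (Sudan Red 7B as end-point indicator); then NaBH4, −78 to 0 °C
Reagents that add atoms: ozone, [O-][O+]=O
Why: Ozonolysis with reductive work-up: the alkene reacts far faster than ring C or the acetal C–H, the indicator dye limits ozone uptake, and NaBH4 reduces the peroxidic products through aldehyde 12 to the alcohol in the same flask, so the β-aryloxy aldehyde cannot enolise; C3 is not touched, and its descriptor changes from R to S only because the priority order of its substituents changes.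

Step 7
Reactants: 13 [(2R,3S)-5-(1,3-dioxolan-2-yl)-2-(3,4,5-trimethoxyphenyl)-2,3-dihydrobenzofuran-3-yl]methanol
Product: 14 (2R,3S)-3-(hydroxymethyl)-2-(3,4,5-trimethoxyphenyl)-2,3-dihydrobenzofuran-5-carbaldehyde
Conditions: 1 M HCl, THF, rt
Reagents that add atoms: water, O
Why: Acid hydrolysis of an aryl dioxolane; dilute acid at room temperature should not ionise the benzylic C2–O1 bond, and the primary alcohol needs no protection.

Step 8
Reactants: 14 (2R,3S)-3-(hydroxymethyl)-2-(3,4,5-trimethoxyphenyl)-2,3-dihydrobenzofuran-5-carbaldehyde
Product: 15 methyl (E)-3-[(2R,3S)-3-(hydroxymethyl)-2-(3,4,5-trimethoxyphenyl)-2,3-dihydrobenzofuran-5-yl]prop-2-enoate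
Conditions: Ph3P=CHCO2Me, toluene, 80 °C
Reagents that add atoms: methyl (triphenylphosphoranylidene)acetate, COC(=O)C=P(c1ccccc1)(c1ccccc1)c1ccccc1
Why: Wittig reaction of an aromatic aldehyde with a stabilised ylide, which should give the E enoate under thermodynamic control of the oxaphosphetane; the free hydroxyl group is tolerated.

Step 9
Reactants: 15 methyl (E)-3-[(2R,3S)-3-(hydroxymethyl)-2-(3,4,5-trimethoxyphenyl)-2,3-dihydrobenzofuran-5-yl]prop-2-enoate
Product: 16 (E)-3-[(2R,3S)-3-(hydroxymethyl)-2-(3,4,5-trimethoxyphenyl)-2,3-dihydrobenzofuran-5-yl]prop-2-en-1-ol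
Conditions: i-Bu2AlH (excess), CH2Cl2, −78 to 0 °C; aqueous potassium sodium tartrate
Reagents that add atoms: none
Why: 1,2-Reduction of an α,β-unsaturated ester to the allylic alcohol by i-Bu2AlH; the free hydroxyl group consumes one equivalent as its alkoxide, and the alkene geometry and both stereocentres are untouched.

## Compound list

1 | benzofuran-5-carbaldehyde | O=Cc1ccc2occc2c1 | starting material
2 | 5-(1,3-dioxolan-2-yl)benzofuran | C1COC(O1)c1ccc2occc2c1 | intermediate
3 | (3,4,5-trimethoxyphenyl)boronic acid | COc1cc(B(O)O)cc(OC)c1OC | starting material
4 | pinacol (2,3-dimethylbutane-2,3-diol) | CC(C)(O)C(C)(C)O | starting material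
5 | 4,4,5,5-tetramethyl-2-(3,4,5-trimethoxyphenyl)-1,3,2-dioxaborolane | COc1cc(B2OC(C)(C)C(C)(C)O2)cc(OC)c1OC | intermediate
6 | allyl acetate | CC(=O)OCC=C | starting material
7 | [5-(1,3-dioxolan-2-yl)benzofuran-2-yl]lithium (formed in the flask) | [Li]c1cc2cc(C3OCCO3)ccc2o1 | intermediate
8 | lithium 2-[5-(1,3-dioxolan-2-yl)benzofuran-2-yl]-4,4,5,5-tetramethyl-2-(3,4,5-trimethoxyphenyl)-1,3,2-dioxaborolan-2-uide (formed in the flask) | [Li+].COc1cc([B-]2(c3cc4cc(C5OCCO5)ccc4o3)OC(C)(C)C(C)(C)O2)cc(OC)c1OC | intermediate
9 | 2-[(2R,3R)-3-allyl-5-(1,3-dioxolan-2-yl)-2-(3,4,5-trimethoxyphenyl)-2,3-dihydrobenzofuran-2-yl]-4,4,5,5-tetramethyl-1,3,2-dioxaborolane (aryl trans to allyl) | COc1cc([C@]2(B3OC(C)(C)C(C)(C)O3)Oc3ccc(C4OCCO4)cc3[C@H]2CC=C)cc(OC)c1OC | intermediate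
10 | (2R,3R)-3-allyl-5-(1,3-dioxolan-2-yl)-2-(3,4,5-trimethoxyphenyl)-2,3-dihydrobenzofuran (trans) | COc1cc([C@@H]2Oc3ccc(C4OCCO4)cc3[C@H]2CC=C)cc(OC)c1OC | intermediate
11 | (2R,3R)-5-(1,3-dioxolan-2-yl)-3-[(E)-prop-1-enyl]-2-(3,4,5-trimethoxyphenyl)-2,3-dihydrobenzofuran (trans) | COc1cc([C@@H]2Oc3ccc(C4OCCO4)cc3[C@H]2/C=C/C)cc(OC)c1OC | intermediate
12 | (2R,3R)-5-(1,3-dioxolan-2-yl)-2-(3,4,5-trimethoxyphenyl)-2,3-dihydrobenzofuran-3-carbaldehyde (trans; formed in the flask) | COc1cc([C@@H]2Oc3ccc(C4OCCO4)cc3[C@H]2C=O)cc(OC)c1OC | intermediate
13 | [(2R,3S)-5-(1,3-dioxolan-2-yl)-2-(3,4,5-trimethoxyphenyl)-2,3-dihydrobenzofuran-3-yl]methanol (trans) | COc1cc([C@@H]2Oc3ccc(C4OCCO4)cc3[C@H]2CO)cc(OC)c1OC | intermediate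
14 | (2R,3S)-3-(hydroxymethyl)-2-(3,4,5-trimethoxyphenyl)-2,3-dihydrobenzofuran-5-carbaldehyde | COc1cc([C@@H]2Oc3ccc(C=O)cc3[C@H]2CO)cc(OC)c1OC | intermediate
15 | methyl (E)-3-[(2R,3S)-3-(hydroxymethyl)-2-(3,4,5-trimethoxyphenyl)-2,3-dihydrobenzofuran-5-yl]prop-2-enoate | COc1cc([C@@H]2Oc3ccc(/C=C/C(=O)OC)cc3[C@H]2CO)cc(OC)c1OC | intermediate
16 | (E)-3-[(2R,3S)-3-(hydroxymethyl)-2-(3,4,5-trimethoxyphenyl)-2,3-dihydrobenzofuran-5-yl]prop-2-en-1-ol | COc1cc([C@@H]2Oc3ccc(/C=C/CO)cc3[C@H]2CO)cc(OC)c1OC | target

## Step count and risks

Total: 9 steps. Longest linear sequence: 8 steps (steps 1 and 3 to 9, from 1); step 2 is a one-step side branch.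

Step 3 (key step). The boron-ate complex 8 may be too weak a carbon nucleophile at C3. Ionisation of allyl acetate would then be followed by transfer of a carbon ligand from boron to palladium and plain allyl–aryl or allyl–benzofuranyl coupling instead of the dearomatising shift. The face selection at C3 may also be lower than with the nitrogen heterocycle. The fallback uses known reactions only, at the price of a resolution; it sets out from 2 and returns at 13.
- Lithiation of 2 with n-BuLi, transmetalation with ZnCl2 and Negishi coupling with 5-bromo-1,2,3-trimethoxybenzene (Pd(PPh3)4) would give 5-(1,3-dioxolan-2-yl)-2-(3,4,5-trimethoxyphenyl)benzofuran F1.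
- Bromination at C3 with N-bromosuccinimide in MeCN would give 3-bromo-5-(1,3-dioxolan-2-yl)-2-(3,4,5-trimethoxyphenyl)benzofuran F2.
- Palladium-catalysed methoxycarbonylation (Pd(OAc)2, Xantphos, CO, MeOH, Et3N) would give methyl 5-(1,3-dioxolan-2-yl)-2-(3,4,5-trimethoxyphenyl)benzofuran-3-carboxylate F3.
- Magnesium in methanol would reduce the C2=C3 bond by electron transfer and protonation to the racemic trans ester, methyl 5-(1,3-dioxolan-2-yl)-2-(3,4,5-trimethoxyphenyl)-2,3-dihydrobenzofuran-3-carboxylate F4.
- LiAlH4 would give racemic trans [5-(1,3-dioxolan-2-yl)-2-(3,4,5-trimethoxyphenyl)-2,3-dihydrobenzofuran-3-yl]methanol F5, which is separated on a chiral stationary phase to give 13.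

Step 4. The fluoroboronate may ionise to a benzylic carbanion before it is protonated, which would erode the C2 configuration; it may also be too hindered to react, or the C2–O1 bond may break. The fallback lets C3 control C2; it sets out from 9 and returns at 10.
- Oxidation of the C–B bond with NaBO3·4H2O in THF/water at 0 °C would give the hemiketal (3R)-3-allyl-5-(1,3-dioxolan-2-yl)-2-(3,4,5-trimethoxyphenyl)-2,3-dihydrobenzofuran-2-ol F6, in equilibrium with its ring-opened hydroxy ketone form.
- NaBH4 in the same flask, before the ketone form can enolise, would give (2R)-2-[5-(1,3-dioxolan-2-yl)-2-hydroxyphenyl]-1-(3,4,5-trimethoxyphenyl)pent-4-en-1-ol F7 as a mixture of C1 epimers.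
- Catalytic camphorsulfonic acid in dry CH2Cl2 over molecular sieves would ionise the trimethoxybenzylic carbinol. The phenol should capture the cation anti to the allyl group, so both epimers of F7 converge on trans 10.

Step 5. The double bond may migrate further, into conjugation with ring A; this would flatten C3 and could end in aromatisation of ring B. The fallback removes the two carbons one at a time without any metal hydride near C3; it sets out from 10 and returns at 13.
- Lemieux–Johnson cleavage of the terminal alkene (OsO4 cat., NaIO4, 2,6-lutidine, dioxane/water) would give 2-[(2R,3R)-5-(1,3-dioxolan-2-yl)-2-(3,4,5-trimethoxyphenyl)-2,3-dihydrobenzofuran-3-yl]acetaldehyde F8.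
- t-BuMe2SiOTf and Et3N would give its silyl enol ether, tert-butyl-dimethyl-[2-[(2R,3R)-5-(1,3-dioxolan-2-yl)-2-(3,4,5-trimethoxyphenyl)-2,3-dihydrobenzofuran-3-yl]ethenoxy]silane F9.
- Ozonolysis of this electron-rich alkene with NaBH4 work-up would pass through 12 and give 13.

Step 6. Ozone may over-oxidise ring C or the acetal C–H once the alkene is consumed. Aldehyde 12 may also enolise before reduction, with loss of O1 from C2 and scrambling of C2. The fallback avoids ozone; it sets out from 11 and returns at 13.
- Dihydroxylation with catalytic OsO4 and N-methylmorpholine N-oxide in acetone/water would give 1-[(2R,3S)-5-(1,3-dioxolan-2-yl)-2-(3,4,5-trimethoxyphenyl)-2,3-dihydrobenzofuran-3-yl]propane-1,2-diol F10.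
- NaIO4 in buffered THF/water would cleave the diol to 12 at neutral pH, and NaBH4 added at once would give 13.

## Further compounds

F1 | step 3 | 5-(1,3-dioxolan-2-yl)-2-(3,4,5-trimethoxyphenyl)benzofuran | COc1cc(-c2cc3cc(C4OCCO4)ccc3o2)cc(OC)c1OC
F2 | step 3 | 3-bromo-5-(1,3-dioxolan-2-yl)-2-(3,4,5-trimethoxyphenyl)benzofuran | COc1cc(-c2oc3ccc(C4OCCO4)cc3c2Br)cc(OC)c1OC
F3 | step 3 | methyl 5-(1,3-dioxolan-2-yl)-2-(3,4,5-trimethoxyphenyl)benzofuran-3-carboxylate | COc1cc(-c2oc3ccc(C4OCCO4)cc3c2C(=O)OC)cc(OC)c1OC
F4 | step 3 | methyl 5-(1,3-dioxolan-2-yl)-2-(3,4,5-trimethoxyphenyl)-2,3-dihydrobenzofuran-3-carboxylate, racemic trans isomer (the 2R,3R enantiomer is drawn) | COc1cc([C@@H]2Oc3ccc(C4OCCO4)cc3[C@H]2C(=O)OC)cc(OC)c1OC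
F5 | step 3 | [5-(1,3-dioxolan-2-yl)-2-(3,4,5-trimethoxyphenyl)-2,3-dihydrobenzofuran-3-yl]methanol, racemic trans isomer (the 2R,3S enantiomer is drawn) | COc1cc([C@@H]2Oc3ccc(C4OCCO4)cc3[C@H]2CO)cc(OC)c1OC
F6 | step 4 | (3R)-3-allyl-5-(1,3-dioxolan-2-yl)-2-(3,4,5-trimethoxyphenyl)-2,3-dihydrobenzofuran-2-ol (both C2 epimers) | COc1cc(C2(O)Oc3ccc(C4OCCO4)cc3[C@H]2CC=C)cc(OC)c1OC
F7 | step 4 | (2R)-2-[5-(1,3-dioxolan-2-yl)-2-hydroxyphenyl]-1-(3,4,5-trimethoxyphenyl)pent-4-en-1-ol (both C1 epimers) | COc1cc(C(O)[C@H](CC=C)c2cc(C3OCCO3)ccc2O)cc(OC)c1OC
F8 | step 5 | 2-[(2R,3R)-5-(1,3-dioxolan-2-yl)-2-(3,4,5-trimethoxyphenyl)-2,3-dihydrobenzofuran-3-yl]acetaldehyde | COc1cc([C@@H]2Oc3ccc(C4OCCO4)cc3[C@H]2CC=O)cc(OC)c1OC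
F9 | step 5 | tert-butyl-dimethyl-[2-[(2R,3R)-5-(1,3-dioxolan-2-yl)-2-(3,4,5-trimethoxyphenyl)-2,3-dihydrobenzofuran-3-yl]ethenoxy]silane (E/Z mixture) | COc1cc([C@@H]2Oc3ccc(C4OCCO4)cc3[C@H]2C=CO[Si](C)(C)C(C)(C)C)cc(OC)c1OC
F10 | step 6 | 1-[(2R,3S)-5-(1,3-dioxolan-2-yl)-2-(3,4,5-trimethoxyphenyl)-2,3-dihydrobenzofuran-3-yl]propane-1,2-diol (mixture of diol diastereomers) | COc1cc([C@@H]2Oc3ccc(C4OCCO4)cc3[C@H]2C(O)C(C)O)cc(OC)c1OC
A1 | alternative 1 | 3,4,5-trimethoxybenzaldehyde | COc1cc(C=O)cc(OC)c1OC
A2 | alternative 1 | methyl 4-(tert-butyldimethylsilyloxy)-3-vinylbenzoate | C=Cc1cc(C(=O)OC)ccc1O[Si](C)(C)C(C)(C)C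
A3 | alternative 1 | methyl 4-(tert-butyldimethylsilyloxy)-3-[(2S,3S)-2-(3,4,5-trimethoxyphenyl)oxetan-3-yl]benzoate (would form as the racemate; the enantiomer leading to 16 is drawn) | COc1cc([C@H]2OC[C@@H]2c2cc(C(=O)OC)ccc2O[Si](C)(C)C(C)(C)C)cc(OC)c1OC
A4 | alternative 2 | methyl (E)-3-[4-hydroxy-3-[(E)-2-(3,4,5-trimethoxyphenyl)ethenyl]phenyl]prop-2-enoate | COC(=O)/C=C/c1ccc(O)c(/C=C/c2cc(OC)c(OC)c(OC)c2)c1
A5 | alternative 2 | methyl (2R,3R)-5-[(E)-3-methoxy-3-oxoprop-1-enyl]-2-(3,4,5-trimethoxyphenyl)-2,3-dihydrobenzofuran-3-carboxylate | COc1cc([C@@H]2Oc3ccc(/C=C/C(=O)OC)cc3[C@H]2C(=O)OC)cc(OC)c1OC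
A6 | alternative 3 | (4S,5R)-4-(tert-butyldimethylsilyloxymethyl)-5-(3,4,5-trimethoxyphenyl)oxolan-2-one | COc1cc([C@@H]2OC(=O)C[C@H]2CO[Si](C)(C)C(C)(C)C)cc(OC)c1OC
A7 | alternative 3 | methyl coumalate (methyl 2-oxopyran-5-carboxylate) | COC(=O)C1=COC(=O)C=C1
A8 | alternative 3 | methyl (2R,3S)-3-(tert-butyldimethylsilyloxymethyl)-2-(3,4,5-trimethoxyphenyl)-2,3-dihydrobenzofuran-5-carboxylate | COc1cc([C@@H]2Oc3ccc(C(=O)OC)cc3[C@H]2CO[Si](C)(C)C(C)(C)C)cc(OC)c1OC
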